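**Retrosynthetic overview** (1H-isochromene numbering; ring A = pyran O2, C1, C3, C4, C4a, C8a; ring B = carbocycle C4a, C5–C8, C8a)
1. The last C–C bond is C4–C4a. It closes ring A on a finished ring B, and only desilylation follows.
2. Enabling feature: C4 is the terminal carbon of a 2-alkoxy-1,3-diene (O2–C3(=C4H2)–CH=CH–CH3), nucleophilic at C4 and held over C4a by the C8a–C1–O2 tether. C4a is the β-carbon of the C8 enone of ring B and carries SPh as a removable activating and leaving group.
3. The diene ether comes from the C1 alcohol and (E)-penta-1,3-diene (alkoxyselenenylation, selenoxide elimination). C1 comes from formaldehyde (Morita–Baylis–Hillman), SPh from thia-Michael addition and chlorination–elimination.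
4. Ring B with C6 and C7 comes from 2-methylcyclohexane-1,3-dione. The crowded C7–O ester bond is made on the achiral dione by α-acyloxylation with trivalent iodine; a Corey–Bakshi–Shibata desymmetrisation then sets both stereocentres.
5. Ring order: ring B (bought as the dione) and the aryl ring (bought) first, ring A last.

Key step: step 10

Assumption: 4-hydroxy-2-methoxy-6-methylbenzoic acid (1) is taken as a purchasable orsellinic acid derivative.

**Step 1**
Reactants: 1 4-hydroxy-2-methoxy-6-methylbenzoic acid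
Product: 3 2-methoxy-6-methyl-4-[(triisopropylsilyl)oxy]benzoic acid, via triisopropylsilyl ester 2 (not isolated)
Conditions: iPr3SiCl (2.3 equiv), imidazole, DMF, rt; then AcOH/THF/H2O, rt
Reagents that add atoms: chlorotri(propan-2-yl)silane, CC(C)[Si](Cl)(C(C)C)C(C)C
Why: Phenol and acid are both silylated and the far more labile silyl ester is then hydrolysed selectively (water attacks silicon, the di-ortho-substituted acyl carbon is shielded), which is routine protecting-group chemistry with no stereocentre involved.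

**Step 2**
Reactants: 4 2-methylcyclohexane-1,3-dione; 3 2-methoxy-6-methyl-4-[(triisopropylsilyl)oxy]benzoic acid
Product: 5 1-methyl-2,6-dioxocyclohexyl 2-methoxy-6-methyl-4-[(triisopropylsilyl)oxy]benzoate (achiral)
Conditions: PhI(OAc)2 (1.1 equiv), 3 (2.3 equiv), PhCl, 50 °C, reduced pressure; then 4, MeCN, rt
Reagents that add atoms: none
Why: Ligand exchange on trivalent iodine gives PhI(O2CAr)2, the enol of 4 attacks iodine and reductive ligand coupling forms the hindered C7–O bond with the carboxylate as O-nucleophile (α-acyloxylation of a 1,3-dicarbonyl compound by a bis(acyloxy)iodoarene), so no tertiary alcohol has to be acylated.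

**Step 3**
Reactants: 5 1-methyl-2,6-dioxocyclohexyl aryl ester
Product: 6 (1R,2R)-2-hydroxy-1-methyl-6-oxocyclohexyl 2-methoxy-6-methyl-4-[(triisopropylsilyl)oxy]benzoate (OH cis to the ester oxygen)
Conditions: (S)-1-methyl-3,3-diphenyltetrahydro-1H,3H-pyrrolo[1,2-c][1,3,2]oxazaborole (20 mol %), BH3·SMe2 (0.7 equiv), THF, −30 °C; MeOH
Reagents that add atoms: none
Why: The Corey–Bakshi–Shibata reduction desymmetrises the enantiotopic ketones: with quaternary C7 as the large group the S catalyst should give the R carbinol, and hydride attack anti to the aroyloxy group selects the carbonyl whose reduction places C6–OH cis to the C7 ester, so both stereocentres are set here.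

**Step 4**
Reactants: 6 hydroxy ketone
Product: 7 (1R,2R)-1-methyl-6-oxo-2-[(triethylsilyl)oxy]cyclohexyl 2-methoxy-6-methyl-4-[(triisopropylsilyl)oxy]benzoate
Conditions: Et3SiOSO2CF3, 2,6-lutidine, CH2Cl2, −78 °C
Reagents that add atoms: triethylsilyl trifluoromethanesulfonate, CC[Si](CC)(CC)OS(=O)(=O)C(F)(F)F
Why: A silyl triflate with a hindered pyridine silylates the crowded secondary alcohol without base-induced retro-aldol cleavage or acyl shift (standard O-silylation, stereocentres untouched).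

**Step 5**
Reactants: 7 silyl-protected ketone
Product: 9 (1R,6R)-1-methyl-2-oxo-6-[(triethylsilyl)oxy]cyclohex-3-en-1-yl 2-methoxy-6-methyl-4-[(triisopropylsilyl)oxy]benzoate, via trimethylsilyl enol ether 8 (not isolated)
Conditions: LiN(SiMe3)2, Me3SiCl, THF, −78 °C; then Pd(OAc)2 (1.05 equiv), MeCN, rt
Reagents that add atoms: none
Why: In this Saegusa–Ito oxidation C8a is the only enolisable position (C7 is quaternary) and the divalent-palladium enolate can lose only the C4a hydride, which gives the C8a=C4a enone.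

**Step 6**
Reactants: 9 enone
Product: 10 (1R,6R)-3-(hydroxymethyl)-1-methyl-2-oxo-6-[(triethylsilyl)oxy]cyclohex-3-en-1-yl 2-methoxy-6-methyl-4-[(triisopropylsilyl)oxy]benzoate
Conditions: aq. CH2O (37 %), 4-(dimethylamino)pyridine (20 mol %), THF/H2O, rt
Reagents that add atoms: formaldehyde, C=O
Why: In this Morita–Baylis–Hillman reaction the amine adds reversibly to C4a, the C8a enolate captures formaldehyde and loss of the amine restores the enone with C1 in place.

**Step 7**
Reactants: 10 hydroxymethyl enone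
Product: 13 (1R,6R)-3-(hydroxymethyl)-1-methyl-2-oxo-4-(phenylsulfanyl)-6-[(triethylsilyl)oxy]cyclohex-3-en-1-yl 2-methoxy-6-methyl-4-[(triisopropylsilyl)oxy]benzoate, via phenylthio ketone 11 (not isolated), via chloro sulfide 12 (not isolated)
Conditions: PhSH, Et3N (10 mol %), CH2Cl2, 0 °C; then N-chlorosuccinimide, 2,6-lutidine, 0 °C → rt
Reagents that add atoms: benzenethiol, Sc1ccccc1
Why: Thia-Michael addition puts sulfur on C4a, S-chlorination with Pummerer-type shift gives the α-chloro sulfide, and loss of HCl toward the acidic C8a–H gives the vinylogous thioester (β-sulfenylation of an enone); the two transient stereocentres disappear.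

**Step 8**
Reactants: 13 vinylogous thioester alcohol; 14 (E)-penta-1,3-diene
Product: 15 (1R,6R)-1-methyl-2-oxo-3-({[(3E)-1-(phenylselanyl)pent-3-en-2-yl]oxy}methyl)-4-(phenylsulfanyl)-6-[(triethylsilyl)oxy]cyclohex-3-en-1-yl 2-methoxy-6-methyl-4-[(triisopropylsilyl)oxy]benzoate (both epimers at the new ether carbon)
Conditions: PhSeCl, AgOSO2CF3, 2,6-di-tert-butyl-4-methylpyridine, 14 (5 equiv), CH2Cl2, −78 → −40 °C
Reagents that add atoms: benzeneselenenyl chloride, Cl[Se]c1ccccc1
Why: In this alkoxyselenenylation of a 1,3-diene PhSe+ adds to the terminal double bond of 14 and the alcohol opens the seleniranium ion at the allylic carbon (Markovnikov 1,2-addition), which forms O2–C3 with selenium on C4; the new ether stereocentre is uncontrolled and is removed in step 9.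

**Step 9**
Reactants: 15 β-alkoxy selenide
Product: 17 (1R,6R)-1-methyl-2-oxo-3-({[(3E)-penta-1,3-dien-2-yl]oxy}methyl)-4-(phenylsulfanyl)-6-[(triethylsilyl)oxy]cyclohex-3-en-1-yl 2-methoxy-6-methyl-4-[(triisopropylsilyl)oxy]benzoate, via selenoxide 16 (not isolated)
Conditions: mCPBA (1.0 equiv), CH2Cl2, −78 °C; then iPr2NEt, → rt
Reagents that add atoms: none
Why: In this selenoxide syn-elimination selenium is oxidised far faster than the deactivated vinyl sulfide, the only β-hydrogen is the allylic C3–H, and fragmentation at or below room temperature gives the 2-alkoxy-1,3-diene without a [3,3] shift of the allyl vinyl ether.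

**Step 10**
Reactants: 17 dienyl ether of the vinylogous thioester
Product: 19 (6R,7R)-7-methyl-8-oxo-3-[(1E)-prop-1-en-1-yl]-6-[(triethylsilyl)oxy]-5,6,7,8-tetrahydro-1H-isochromen-7-yl 2-methoxy-6-methyl-4-[(triisopropylsilyl)oxy]benzoate, via silyl enol ether 18 (not isolated)
Conditions: Me3SiOSO2CF3 (1.2 equiv), 2,6-di-tert-butyl-4-methylpyridine (1.5 equiv), CH2Cl2, −78 → 0 °C
Reagents that add atoms: none
Why: Proposed new method: O-silylation of the C8 carbonyl turns the vinylogous thioester into a 1-siloxy-3-(phenylsulfanyl)allyl cation (a vinylogous thionium ion), C4 of the tethered 2-alkoxydiene adds to its C4a terminus, the C3 oxocarbenium ion loses the C4 proton to the hindered pyridine to give 18, and the doubly allylic C4a–S bond of 18 then ionises with silyl transfer to sulfur, which leaves ring A and the O2–C3=C4–C4a=C8a–C8=O chromophore at the final oxidation level. The closest known reaction types are the Mukaiyama–Michael addition of enol ethers to silyl-triflate-activated vinylogous esters (4-siloxypyrylium ions), thionium-ion (Pummerer-type) cyclisations onto enol ethers and the addition–elimination of carbon nucleophiles on β-(arylsulfanyl) enones; what is new is their union in a ring closure by a plain alkyl enol ether. Ring A closes 6-endo-trig with respect to the C4a=C8a bond (tether C8a–C1–O2–C3, new bond C4–C4a). The only new stereocentre, C4a in 18, is erased by the elimination, and C6 and C7 are not involved. The step needs attack at C4a rather than at C8, the other terminus of the allyl cation, which the neopentylic position of C8 beside quaternary C7 should secure, and it needs proton loss from C4 rather than from the propenyl methyl group, which is reversible and funnels to the fully conjugated 19. Since 17 is also an allyl vinyl ether, a competing [3,3] shift would form the same C4–C4a bond.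

**Step 11**
Reactants: 19 bis-silyl ether
Product: 20 (6R,7R)-6-hydroxy-7-methyl-8-oxo-3-[(1E)-prop-1-en-1-yl]-5,6,7,8-tetrahydro-1H-isochromen-7-yl 4-hydroxy-2-methoxy-6-methylbenzoate
Conditions: Bu4NF, AcOH (1:1), THF, 0 °C → rt
Reagents that add atoms: none
Why: Buffered fluoride cleaves the aryl and the secondary silyl ether (desilylation), and the near-neutral medium avoids retro-aldol opening of the β-hydroxy ketone and migration of the hindered ester; no stereocentre is affected.

**Compound list**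
1 | 4-hydroxy-2-methoxy-6-methylbenzoic acid | Cc1cc(O)cc(OC)c1C(=O)O | starting material
2 | triisopropylsilyl 2-methoxy-6-methyl-4-[(triisopropylsilyl)oxy]benzoate | Cc1cc(O[Si](C(C)C)(C(C)C)C(C)C)cc(OC)c1C(=O)O[Si](C(C)C)(C(C)C)C(C)C | intermediate
3 | 2-methoxy-6-methyl-4-[(triisopropylsilyl)oxy]benzoic acid | Cc1cc(O[Si](C(C)C)(C(C)C)C(C)C)cc(OC)c1C(=O)O | intermediate
4 | 2-methylcyclohexane-1,3-dione | CC1C(=O)CCCC1=O | starting material
5 | 1-methyl-2,6-dioxocyclohexyl 2-methoxy-6-methyl-4-[(triisopropylsilyl)oxy]benzoate | CC1(OC(=O)c2c(C)cc(O[Si](C(C)C)(C(C)C)C(C)C)cc2OC)C(=O)CCCC1=O | intermediate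
6 | (1R,2R)-2-hydroxy-1-methyl-6-oxocyclohexyl 2-methoxy-6-methyl-4-[(triisopropylsilyl)oxy]benzoate | O=C1[C@](C)(OC(=O)c2c(C)cc(O[Si](C(C)C)(C(C)C)C(C)C)cc2OC)[C@H](O)CCC1 | intermediate
7 | (1R,2R)-1-methyl-6-oxo-2-[(triethylsilyl)oxy]cyclohexyl 2-methoxy-6-methyl-4-[(triisopropylsilyl)oxy]benzoate | O=C1[C@](C)(OC(=O)c2c(C)cc(O[Si](C(C)C)(C(C)C)C(C)C)cc2OC)[C@H](O[Si](CC)(CC)CC)CCC1 | intermediate
8 | trimethylsilyl enol ether of 7 (C8=C8a, configuration at C6 and C7 as in 7) | C[Si](C)(C)OC=1[C@](C)(OC(=O)c2c(C)cc(O[Si](C(C)C)(C(C)C)C(C)C)cc2OC)[C@H](O[Si](CC)(CC)CC)CCC=1 | intermediate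
9 | (1R,6R)-1-methyl-2-oxo-6-[(triethylsilyl)oxy]cyclohex-3-en-1-yl 2-methoxy-6-methyl-4-[(triisopropylsilyl)oxy]benzoate | O=C1[C@](C)(OC(=O)c2c(C)cc(O[Si](C(C)C)(C(C)C)C(C)C)cc2OC)[C@H](O[Si](CC)(CC)CC)CC=C1 | intermediate
10 | (1R,6R)-3-(hydroxymethyl)-1-methyl-2-oxo-6-[(triethylsilyl)oxy]cyclohex-3-en-1-yl 2-methoxy-6-methyl-4-[(triisopropylsilyl)oxy]benzoate | O=C1[C@](C)(OC(=O)c2c(C)cc(O[Si](C(C)C)(C(C)C)C(C)C)cc2OC)[C@H](O[Si](CC)(CC)CC)CC=C1CO | intermediate
11 | 3-(hydroxymethyl)-1-methyl-2-oxo-4-(phenylsulfanyl)-6-[(triethylsilyl)oxy]cyclohexyl 2-methoxy-6-methyl-4-[(triisopropylsilyl)oxy]benzoate (C6, C7 as in 10; C4a, C8a epimers) | O=C1[C@](C)(OC(=O)c2c(C)cc(O[Si](C(C)C)(C(C)C)C(C)C)cc2OC)[C@H](O[Si](CC)(CC)CC)CC(Sc3ccccc3)C1CO | intermediate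
12 | 4-chloro-3-(hydroxymethyl)-1-methyl-2-oxo-4-(phenylsulfanyl)-6-[(triethylsilyl)oxy]cyclohexyl 2-methoxy-6-methyl-4-[(triisopropylsilyl)oxy]benzoate (C6, C7 as in 10) | O=C1[C@](C)(OC(=O)c2c(C)cc(O[Si](C(C)C)(C(C)C)C(C)C)cc2OC)[C@H](O[Si](CC)(CC)CC)CC(Cl)(Sc3ccccc3)C1CO | intermediate
13 | (1R,6R)-3-(hydroxymethyl)-1-methyl-2-oxo-4-(phenylsulfanyl)-6-[(triethylsilyl)oxy]cyclohex-3-en-1-yl 2-methoxy-6-methyl-4-[(triisopropylsilyl)oxy]benzoate | O=C1[C@](C)(OC(=O)c2c(C)cc(O[Si](C(C)C)(C(C)C)C(C)C)cc2OC)[C@H](O[Si](CC)(CC)CC)CC(Sc3ccccc3)=C1CO | intermediate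
14 | (E)-penta-1,3-diene | C=C/C=C/C | starting material
15 | (1R,6R)-1-methyl-2-oxo-3-({[(3E)-1-(phenylselanyl)pent-3-en-2-yl]oxy}methyl)-4-(phenylsulfanyl)-6-[(triethylsilyl)oxy]cyclohex-3-en-1-yl 2-methoxy-6-methyl-4-[(triisopropylsilyl)oxy]benzoate (epimers at the ether carbon) | O=C1[C@](C)(OC(=O)c2c(C)cc(O[Si](C(C)C)(C(C)C)C(C)C)cc2OC)[C@H](O[Si](CC)(CC)CC)CC(Sc3ccccc3)=C1COC(C[Se]c3ccccc3)/C=C/C | intermediate
16 | selenoxide of 15 | O=C1[C@](C)(OC(=O)c2c(C)cc(O[Si](C(C)C)(C(C)C)C(C)C)cc2OC)[C@H](O[Si](CC)(CC)CC)CC(Sc3ccccc3)=C1COC(C[Se](=O)c3ccccc3)/C=C/C | intermediate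
17 | (1R,6R)-1-methyl-2-oxo-3-({[(3E)-penta-1,3-dien-2-yl]oxy}methyl)-4-(phenylsulfanyl)-6-[(triethylsilyl)oxy]cyclohex-3-en-1-yl 2-methoxy-6-methyl-4-[(triisopropylsilyl)oxy]benzoate | O=C1[C@](C)(OC(=O)c2c(C)cc(O[Si](C(C)C)(C(C)C)C(C)C)cc2OC)[C@H](O[Si](CC)(CC)CC)CC(Sc3ccccc3)=C1COC(=C)/C=C/C | intermediate
18 | 7-methyl-4a-(phenylsulfanyl)-3-[(1E)-prop-1-en-1-yl]-6-[(triethylsilyl)oxy]-8-[(trimethylsilyl)oxy]-4a,5,6,7-tetrahydro-1H-isochromen-7-yl 2-methoxy-6-methyl-4-[(triisopropylsilyl)oxy]benzoate (C6, C7 as in 19; C4a undefined) | C/C=C/C1=CC2(Sc3ccccc3)C(CO1)=C(O[Si](C)(C)C)[C@](C)(OC(=O)c1c(C)cc(O[Si](C(C)C)(C(C)C)C(C)C)cc1OC)[C@H](O[Si](CC)(CC)CC)C2 | intermediate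
19 | (6R,7R)-7-methyl-8-oxo-3-[(1E)-prop-1-en-1-yl]-6-[(triethylsilyl)oxy]-5,6,7,8-tetrahydro-1H-isochromen-7-yl 2-methoxy-6-methyl-4-[(triisopropylsilyl)oxy]benzoate | C/C=C/C1=CC2=C(CO1)C(=O)[C@](C)(OC(=O)c1c(C)cc(O[Si](C(C)C)(C(C)C)C(C)C)cc1OC)[C@H](O[Si](CC)(CC)CC)C2 | intermediate
20 | (6R,7R)-6-hydroxy-7-methyl-8-oxo-3-[(1E)-prop-1-en-1-yl]-5,6,7,8-tetrahydro-1H-isochromen-7-yl 4-hydroxy-2-methoxy-6-methylbenzoate | C/C=C/C1=CC2=C(CO1)C(=O)[C@](C)(OC(=O)c1c(C)cc(O)cc1OC)[C@H](O)C2 | target

**Step count and risks**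
Total step count: 11. Longest linear sequence: 11 steps (1 → 20; compounds 4 and 14 enter as purchased inputs).

Steps most likely to fail:

1. Step 10 (Proposed new method). Ionisation of the allylic C1–O2 bond or cationic oligomerisation of the alkoxydiene may outrun the 6-endo C–C bond formation, or the adduct may stall before the thio group is lost. The fallback uses known chemistry and sets out from 17. Claisen rearrangement in toluene at 100 °C (trace of iPr2NEt) gives the ring-opened 2-methylidene 1,5-diketone F1. DBU then removes benzenethiol by E1cB elimination across C4–C4a to give the Z-dienone F2, whose oxa-6π electrocyclisation restores the pyran and returns to the route at 19.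

2. Step 8. Capture of the seleniranium ion by a single equivalent of the neopentyl-like primary alcohol may be slow, so that 1,4-addition across the diene or selenenylation of the vinyl sulfide competes. In the fallback the ether is made at O2–C1 instead of O2–C3. Hydroxyselenenylation of 14 (PhSeCl, MeCN/H2O) gives 1-(phenylselanyl)pent-3-en-2-ol F3, Appel bromination of 13 (CBr4, PPh3) gives the allylic bromide F4, and silver-assisted etherification of F4 with F3 (AgOSO2CF3, 2,6-di-tert-butyl-4-methylpyridine, CH2Cl2) returns to the route at 15.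

3. Step 2. Incomplete ligand exchange on iodine (transfer of acetate) or slow ligand coupling of the crowded carboxylate may let oxidative degradation of the dione take over. The fallback sets out from 4: hydroxylation with dimethyldioxirane gives 2-hydroxy-2-methylcyclohexane-1,3-dione F5, which is esterified with 3 through its mixed anhydride with (CF3CO)2O (the acylium pathway open to di-ortho-substituted benzoic acids) and returns to the route at 5.

**Further compounds**
F1 | step 10 | 1-methyl-3-methylidene-2-oxo-4-[(3E)-2-oxopent-3-en-1-yl]-4-(phenylsulfanyl)-6-[(triethylsilyl)oxy]cyclohexyl 2-methoxy-6-methyl-4-[(triisopropylsilyl)oxy]benzoate (C6, C7 as in 17; C4a undefined) | O=C1[C@](C)(OC(=O)c2c(C)cc(O[Si](C(C)C)(C(C)C)C(C)C)cc2OC)[C@H](O[Si](CC)(CC)CC)CC(Sc3ccccc3)(CC(=O)/C=C/C)C1=C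
F2 | step 10 | (1R,6R,4Z)-1-methyl-3-methylidene-2-oxo-4-[(3E)-2-oxopent-3-en-1-ylidene]-6-[(triethylsilyl)oxy]cyclohexyl 2-methoxy-6-methyl-4-[(triisopropylsilyl)oxy]benzoate | O=C1[C@](C)(OC(=O)c2c(C)cc(O[Si](C(C)C)(C(C)C)C(C)C)cc2OC)[C@H](O[Si](CC)(CC)CC)C/C(=C/C(=O)/C=C/C)C1=C
F3 | step 8 | (3E)-1-(phenylselanyl)pent-3-en-2-ol (racemic) | OC(C[Se]c1ccccc1)/C=C/C
F4 | step 8 | (1R,6R)-3-(bromomethyl)-1-methyl-2-oxo-4-(phenylsulfanyl)-6-[(triethylsilyl)oxy]cyclohex-3-en-1-yl 2-methoxy-6-methyl-4-[(triisopropylsilyl)oxy]benzoate | O=C1[C@](C)(OC(=O)c2c(C)cc(O[Si](C(C)C)(C(C)C)C(C)C)cc2OC)[C@H](O[Si](CC)(CC)CC)CC(Sc3ccccc3)=C1CBr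
F5 | step 2 | 2-hydroxy-2-methylcyclohexane-1,3-dione | CC1(O)C(=O)CCCC1=O
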